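The target is cut at C7–C8 of ring B: the C7 isopropenyl group next to the C8 carbonyl is the retron of an intramolecular carbonyl-ene reaction between a C8 aldehyde and a prenyl group on C5. In one operation the key step closes ring B, sets C7, and turns the prenyl unit into the isopropenyl group. Its precursor is a fully substituted ring-A cyclohexane that carries, cis to each other, the prenyl group on C5 and an α-angeloyloxy acetaldehyde arm on C10. C9 already bears its oxygen and both angelates are in place, so that only one oxidation follows the ring closure.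

Key step: step 13

Remark: ring atoms carry eremophilane numbers throughout (C3 oxygenated, C4 and C5 methyl-bearing, C10 ring fusion); β is the face of the C5 methyl group; angelate = (Z)-2-methylbut-2-enoate.
Assumption: the (R,R)-salen–Cr(III) catalyst of step 1 is taken to block the Cα-Re face of 1; if the sense proves opposite, the (S,S)-catalyst is used with no other change (the same holds for the auxiliary of its fallback).

Step 1
Reactants: 1 (E)-2-methylbut-2-enal; 2 (E)-3-(tert-butyldimethylsilyloxy)-N,N-dimethylbuta-1,3-dien-1-amine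
Product: 3 (1R,2S,6S)-4-(tert-butyldimethylsilyloxy)-2-(dimethylamino)-1,6-dimethylcyclohex-3-ene-1-carbaldehyde (endo adduct)
Conditions: (R,R)-(salen)Cr(III)SbF6 (5 mol%), 4 Å MS, CH2Cl2, −40 °C
Reagents that add atoms: diene 2, CN(C)/C=C/C(=C)O[Si](C)(C)C(C)(C)C
Why: Lewis-acid-catalysed Diels–Alder reaction of a 1-amino-3-siloxy diene with an α,β-disubstituted enal; the siloxy-activated CH2 terminus bonds to C4 and the amino terminus to C5, the E geometry of 1 makes the C4 and C5 methyl groups cis, and the catalyst leaves the Cα-Si face open, which fixes both centres absolutely.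

Step 2
Reactants: 3; 4 (methoxymethyl)triphenylphosphonium chloride
Product: 6 2-[(1R,6S)-1,6-dimethyl-4-oxocyclohex-2-en-1-yl]acetaldehyde, via enol ether 5 (not isolated)
Conditions: 4, KHMDS, THF, 0 °C; 3, −78 → 0 °C; then 1 M HCl, THF, rt
Reagents that add atoms: phosphonium salt 4, COC[P+](c1ccccc1)(c1ccccc1)c1ccccc1.[Cl-]; water, O
Why: Wittig methoxymethylenation of the aldehyde on the intact cycloadduct, then one acid treatment should hydrolyse both enol ethers and eliminate dimethylamine from the β-amino ketone, giving the enone and the homologated aldehyde without touching C4 or C5.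

Step 3
Reactants: 6; 7 isopropyltriphenylphosphonium iodide
Product: 8 (4R,5S)-4,5-dimethyl-4-(3-methylbut-2-en-1-yl)cyclohex-2-en-1-one
Conditions: 7, n-BuLi, THF, 0 °C; 6, −78 → 0 °C
Reagents that add atoms: phosphonium salt 7, CC(C)[P+](c1ccccc1)(c1ccccc1)c1ccccc1.[I-]
Why: Wittig olefination; the unstabilised ylide should react with the unhindered aldehyde much faster than with the enone carbonyl, which installs the prenyl group on C5.

Step 4
Reactants: 8
Product: 10 (4S,5R,6S)-6-hydroxy-4,5-dimethyl-4-(3-methylbut-2-en-1-yl)cyclohex-2-en-1-one, via potassium dienolate 9 (not isolated)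
Conditions: KHMDS, THF, −78 °C; 2-(phenylsulfonyl)-3-phenyloxaziridine, −78 °C; NH4Cl
Reagents that add atoms: 2-(phenylsulfonyl)-3-phenyloxaziridine, O=S(=O)(c1ccccc1)N1OC1c1ccccc1
Why: oxaziridine hydroxylation of the cross-conjugated enolate (C3 is the only enolisable position because C5 is quaternary); the oxidant should approach C3 anti to the pseudoaxial methyl group next to it, giving the 3α-alcohol trans to the C4 methyl, which is also the more stable diequatorial epimer.

Step 5
Reactants: 10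
Product: 11 (4S,5R,6S)-6-(tert-butyldimethylsilyloxy)-4,5-dimethyl-4-(3-methylbut-2-en-1-yl)cyclohex-2-en-1-one
Conditions: TBSOTf, 2,6-lutidine, CH2Cl2, −78 °C
Reagents that add atoms: tert-butyldimethylsilyl triflate, CC(C)(C)[Si](C)(C)OS(=O)(=O)C(F)(F)F
Why: silylation of the secondary alcohol protects O3 against the organometallic and triflating reagents of step 6.

Step 6
Reactants: 11; 12 (Z)-1-bromo-2-ethoxyethene
Product: 14 (3S,4S,5R,6S)-6-(tert-butyldimethylsilyloxy)-3-[(Z)-2-ethoxyethenyl]-4,5-dimethyl-4-(3-methylbut-2-en-1-yl)cyclohex-1-en-1-yl trifluoromethanesulfonate, via lithium enolate 13 (not isolated)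
Conditions: 12, t-BuLi, Et2O, −78 °C; CuI, −40 °C; 11, −78 → −30 °C; then PhNTf2, THF, −78 °C → rt
Reagents that add atoms: bromide 12, CCO/C=C\Br; N-phenylbis(trifluoromethanesulfonimide), O=S(=O)(N(c1ccccc1)S(=O)(=O)C(F)(F)F)C(F)(F)F
Why: conjugate addition of a β-alkoxyvinyl cuprate (a masked acetaldehyde anion) with regiospecific O-triflation of the enolate; the cuprate should enter C10 axially from the α face, anti to the pseudoaxial 5β-methyl of the half-chair that keeps O3 and the C4 methyl equatorial, so the new arm is cis to the prenyl group.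

Step 7
Reactants: 14
Product: 15 tert-butyl({(1R,4R,5S,6R)-4-[(Z)-2-ethoxyethenyl]-5,6-dimethyl-5-(3-methylbut-2-en-1-yl)cyclohex-2-en-1-yl}oxy)dimethylsilane
Conditions: Pd(PPh3)4 (5 mol%), Bu3SnH, LiCl, THF, 60 °C
Reagents that add atoms: none
Why: palladium-catalysed hydride reduction of the enol triflate removes the C2 oxygen under neutral conditions that the enol ether and silyl ether tolerate.

Step 8
Reactants: 15
Product: 17 (1R)-1-[(1S,4R,5R,6R)-4-(tert-butyldimethylsilyloxy)-5,6-dimethyl-6-(3-methylbut-2-en-1-yl)cyclohex-2-en-1-yl]-2,2-diethoxyethan-1-ol, via epoxy ether 16 (not isolated)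
Conditions: mCPBA (1.0 equiv), EtOH/CH2Cl2, −78 → −20 °C
Reagents that add atoms: 3-chloroperbenzoic acid, OOC(=O)c1cccc(Cl)c1; ethanol, CCO
Why: peracid epoxidation of the electron-rich enol ether (much faster than the other two alkenes) and ethanolysis of the alkoxy epoxide at the acetal carbon; allylic 1,3-strain of the Z-enol ether holds the C10–H in the alkene plane, so the oxidant should attack the face remote from quaternary C5 and make C9 R, the 9β-oxygen of the target.

Step 9
Reactants: 17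
Product: 18 (1R)-1-[(1S,2R,3R,4R)-4-(tert-butyldimethylsilyloxy)-2,3-dimethyl-2-(3-methylbut-2-en-1-yl)cyclohexyl]-2,2-diethoxyethan-1-ol
Conditions: 2-nitrobenzenesulfonohydrazide, Et3N, CH2Cl2, rt
Reagents that add atoms: none
Why: diimide reduction, which should saturate the cis-disubstituted C1=C2 alkene and leave the trisubstituted prenyl alkene.

Step 10
Reactants: 18
Product: 19 (1R)-2,2-diethoxy-1-[(1S,2R,3R,4R)-4-hydroxy-2,3-dimethyl-2-(3-methylbut-2-en-1-yl)cyclohexyl]ethan-1-ol
Conditions: TBAF, THF, rt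
Reagents that add atoms: none
Why: fluoride cleavage of the silyl ether frees O3 while the acetal and the alkene are inert.

Step 11
Reactants: 19; 20 (Z)-2-methylbut-2-enoic acid (angelic acid)
Product: 22 (1R)-1-[(1S,2R,3R,4R)-4-(angeloyloxy)-2,3-dimethyl-2-(3-methylbut-2-en-1-yl)cyclohexyl]-2,2-diethoxyethyl angelate, via 3-O-monoangelate 21 (not isolated)
Conditions: 20, 2,4,6-trichlorobenzoyl chloride, Et3N, toluene, rt; then 19, 80 °C
Reagents that add atoms: angelic acid 20, C/C=C(/C)C(=O)O
Why: Yamaguchi-type mixed-anhydride esterification run without DMAP, the established way to make angelates without Z to E isomerisation; the ring hydroxyl should react first and the more hindered C9 hydroxyl on heating.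

Step 12
Reactants: 22
Product: 24 (1R)-1-[(1S,2R,3R,4R)-4-(angeloyloxy)-2,3-dimethyl-2-(3-methylbut-2-en-1-yl)cyclohexyl]-2-oxoethyl angelate, via collidinium salt 23 (not isolated)
Conditions: TESOTf, 2,4,6-collidine, CH2Cl2, 0 °C; then H2O
Reagents that add atoms: water, O
Why: chemoselective acetal cleavage through a pyridinium N,O-acetal salt; the aldehyde appears only on aqueous quench in buffered medium, so neither the prenyl alkene nor the angelates meet protic acid.

Step 13
Reactants: 24
Product: 25 3α,9β-bis(angeloyloxy)-10βH-eremophil-11-en-8α-ol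
Conditions: Me2AlCl (2.5 equiv), CH2Cl2, −78 → −20 °C
Reagents that add atoms: none
Why: Me2AlCl binds the aldehyde oxygen, and C8 then bonds to C7 of the trisubstituted alkene while a hydrogen of a terminal methyl group passes to oxygen through a six-centre array, so the C7–C8 bond, the C8 alkoxide and the isopropenyl group arise in one concerted event. This is a Lewis-acid-promoted type I intramolecular carbonyl-ene reaction of the citronellal-to-isopulegol kind. Ring B closes in the 6-exo sense (C11 stays outside the new ring) through a chair built on the ground-state chair of ring A, in which the 3-angelate and the C4 methyl are equatorial, the C5 methyl and the C10 arm axial and the C5 arm equatorial. C7 is controlled by that chair: the isopropylidene carbon sits equatorial on the forming ring, because an axial 7α placement would clash 1,3-diaxially with the C4–C5 bond, which gives the 7β-isopropenyl group; the complexed oxygen is also equatorial, giving the 8α-alcohol that step 14 removes. The step needs C7 selectivity and ene closure in preference to cationic (Prins, chloride-capture) paths or acyl transfer; the cis arms, the C9 angelate that is equatorial in the same chair, the syn-diaxial clash that disfavours the flipped ring-A chair, and the proton-scavenging methylaluminium reagent at low temperature should secure this.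

Step 14
Reactants: 25
Product: 26 3α,9β-bis(angeloyloxy)-10βH-eremophil-11-en-8-one, (3R,4R,5R,7R,9R,10S), CNP0174755.1
Conditions: Dess–Martin periodinane, pyridine, CH2Cl2, 0 °C
Reagents that add atoms: none
Why: Dess–Martin oxidation of the secondary alcohol under buffered, non-basic conditions, so that the epimerisable C7 and C9 centres and the β,γ-position of the isopropenyl alkene should stay as they are.

Compound list
1 | (E)-2-methylbut-2-enal (tiglaldehyde) | C/C=C(\C)C=O | starting material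
2 | (E)-3-(tert-butyldimethylsilyloxy)-N,N-dimethylbuta-1,3-dien-1-amine | CN(C)/C=C/C(=C)O[Si](C)(C)C(C)(C)C | starting material
3 | (1R,2S,6S)-4-(tert-butyldimethylsilyloxy)-2-(dimethylamino)-1,6-dimethylcyclohex-3-ene-1-carbaldehyde | O=C[C@]1(C)[C@@H](C)CC(O[Si](C)(C)C(C)(C)C)=C[C@@H]1N(C)C | intermediate
4 | (methoxymethyl)triphenylphosphonium chloride | COC[P+](c1ccccc1)(c1ccccc1)c1ccccc1.[Cl-] | starting material
5 | methyl enol ether of 3 (2-methoxyethenyl in place of formyl, E/Z mixture) | COC=C[C@]1(C)[C@@H](C)CC(O[Si](C)(C)C(C)(C)C)=C[C@@H]1N(C)C | intermediate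
6 | 2-[(1R,6S)-1,6-dimethyl-4-oxocyclohex-2-en-1-yl]acetaldehyde | O=CC[C@]1(C)[C@@H](C)CC(=O)C=C1 | intermediate
7 | isopropyltriphenylphosphonium iodide | CC(C)[P+](c1ccccc1)(c1ccccc1)c1ccccc1.[I-] | starting material
8 | (4R,5S)-4,5-dimethyl-4-(3-methylbut-2-en-1-yl)cyclohex-2-en-1-one | CC(C)=CC[C@]1(C)[C@@H](C)CC(=O)C=C1 | intermediate
9 | potassium cross-conjugated dienolate of 8 (C2–O, C2=C3) | CC(C)=CC[C@]1(C)[C@@H](C)C=C([O-])C=C1.[K+] | intermediate
10 | (4S,5R,6S)-6-hydroxy-4,5-dimethyl-4-(3-methylbut-2-en-1-yl)cyclohex-2-en-1-one | CC(C)=CC[C@]1(C)[C@@H](C)[C@H](O)C(=O)C=C1 | intermediate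
11 | (4S,5R,6S)-6-(tert-butyldimethylsilyloxy)-4,5-dimethyl-4-(3-methylbut-2-en-1-yl)cyclohex-2-en-1-one | CC(C)=CC[C@]1(C)[C@@H](C)[C@H](O[Si](C)(C)C(C)(C)C)C(=O)C=C1 | intermediate
12 | (Z)-1-bromo-2-ethoxyethene | CCO/C=C\Br | starting material
13 | lithium C1=C2 enolate of the 10α-[(Z)-2-ethoxyethenyl] adduct of 11 | CCO/C=C\[C@H]1C=C([O-])[C@@H](O[Si](C)(C)C(C)(C)C)[C@H](C)[C@@]1(C)CC=C(C)C.[Li+] | intermediate
14 | (3S,4S,5R,6S)-6-(tert-butyldimethylsilyloxy)-3-[(Z)-2-ethoxyethenyl]-4,5-dimethyl-4-(3-methylbut-2-en-1-yl)cyclohex-1-en-1-yl trifluoromethanesulfonate | CCO/C=C\[C@H]1C=C(OS(=O)(=O)C(F)(F)F)[C@@H](O[Si](C)(C)C(C)(C)C)[C@H](C)[C@@]1(C)CC=C(C)C | intermediate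
15 | tert-butyl({(1R,4R,5S,6R)-4-[(Z)-2-ethoxyethenyl]-5,6-dimethyl-5-(3-methylbut-2-en-1-yl)cyclohex-2-en-1-yl}oxy)dimethylsilane | CCO/C=C\[C@H]1C=C[C@@H](O[Si](C)(C)C(C)(C)C)[C@H](C)[C@@]1(C)CC=C(C)C | intermediate
16 | cis-2-ethoxy-3-(cyclohexenyl)oxirane from 15 (epoxide oxygen on C9 as in 17) | CCO[C@@H]1O[C@@H]1[C@H]2C=C[C@@H](O[Si](C)(C)C(C)(C)C)[C@H](C)[C@@]2(C)CC=C(C)C | intermediate
17 | (1R)-1-[(1S,4R,5R,6R)-4-(tert-butyldimethylsilyloxy)-5,6-dimethyl-6-(3-methylbut-2-en-1-yl)cyclohex-2-en-1-yl]-2,2-diethoxyethan-1-ol | CCOC(OCC)[C@H](O)[C@H]1C=C[C@@H](O[Si](C)(C)C(C)(C)C)[C@H](C)[C@@]1(C)CC=C(C)C | intermediate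
18 | (1R)-1-[(1S,2R,3R,4R)-4-(tert-butyldimethylsilyloxy)-2,3-dimethyl-2-(3-methylbut-2-en-1-yl)cyclohexyl]-2,2-diethoxyethan-1-ol | CCOC(OCC)[C@H](O)[C@H]1CC[C@@H](O[Si](C)(C)C(C)(C)C)[C@H](C)[C@@]1(C)CC=C(C)C | intermediate
19 | (1R)-2,2-diethoxy-1-[(1S,2R,3R,4R)-4-hydroxy-2,3-dimethyl-2-(3-methylbut-2-en-1-yl)cyclohexyl]ethan-1-ol | CCOC(OCC)[C@H](O)[C@H]1CC[C@@H](O)[C@H](C)[C@@]1(C)CC=C(C)C | intermediate
20 | (Z)-2-methylbut-2-enoic acid (angelic acid) | C/C=C(/C)C(=O)O | starting material
21 | 3-O-angelate of 19 (C9 hydroxyl free) | CCOC(OCC)[C@H](O)[C@H]1CC[C@@H](OC(=O)/C(C)=C\C)[C@H](C)[C@@]1(C)CC=C(C)C | intermediate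
22 | (1R)-1-[(1S,2R,3R,4R)-4-(angeloyloxy)-2,3-dimethyl-2-(3-methylbut-2-en-1-yl)cyclohexyl]-2,2-diethoxyethyl angelate | CCOC(OCC)[C@H](OC(=O)/C(C)=C\C)[C@H]1CC[C@@H](OC(=O)/C(C)=C\C)[C@H](C)[C@@]1(C)CC=C(C)C | intermediate
23 | 1-(C8-ethoxyalkyl)-2,4,6-trimethylpyridinium triflate derived from 22 | CCOC([n+]1c(C)cc(C)cc1C)[C@H](OC(=O)/C(C)=C\C)[C@H]1CC[C@@H](OC(=O)/C(C)=C\C)[C@H](C)[C@@]1(C)CC=C(C)C.[O-]S(=O)(=O)C(F)(F)F | intermediate
24 | (1R)-1-[(1S,2R,3R,4R)-4-(angeloyloxy)-2,3-dimethyl-2-(3-methylbut-2-en-1-yl)cyclohexyl]-2-oxoethyl angelate (key-step precursor) | O=C[C@H](OC(=O)/C(C)=C\C)[C@H]1CC[C@@H](OC(=O)/C(C)=C\C)[C@H](C)[C@@]1(C)CC=C(C)C | intermediate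
25 | 3α,9β-bis(angeloyloxy)-10βH-eremophil-11-en-8α-ol, (3R,4R,5R,7R,8R,9R,10S) (key-step product) | C=C(C)[C@H]1C[C@@]2(C)[C@H](CC[C@@H](OC(=O)/C(C)=C\C)[C@@H]2C)[C@@H](OC(=O)/C(C)=C\C)[C@@H]1O | intermediate
26 | 3α,9β-bis(angeloyloxy)-10βH-eremophil-11-en-8-one, (3R,4R,5R,7R,9R,10S) | C=C(C)[C@H]1C[C@@]2(C)[C@H](CC[C@@H](OC(=O)/C(C)=C\C)[C@@H]2C)[C@@H](OC(=O)/C(C)=C\C)C1=O | target

Total step count: 14. Longest linear sequence: 14 steps (1 and 2 to 26).

Steps most likely to fail

Step 13. What may go wrong: transfer of the C9 angeloyl group to the neighbouring C8 aluminium alkoxide, or chelation of the α-acyloxy aldehyde that diverts the closure towards cationic products. The fallback runs the same ring closure with silyl ethers on O3 and O9 and acylates last. It sets out from 18: silylation (TBSOTf, 2,6-lutidine) should give the bis-silyl ether acetal F1; mild hydrolysis (PPTS, acetone–water) the α-silyloxy aldehyde F2; Me2AlCl the bis-silylated 8α-alcohol F3; Dess–Martin oxidation the ketone F4; HF·pyridine the dihydroxy ketone F5. Mixed-anhydride angeloylation of both hydroxyls then comes back to the route at 26. The price is an acylation on the base-sensitive ketone.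

Step 1. What may go wrong: slow cycloaddition and poor facial discrimination with the trisubstituted enal under catalyst control. The fallback puts the stereocontrol on the diene. It sets out from 1. Condensation of (E)-4-methoxybut-3-en-2-one with (2S,5S)-2,5-diphenylpyrrolidine should give the vinylogous amide F6, and KHMDS/TBSCl the chiral aminosiloxy diene F7. Thermal Diels–Alder reaction with 1 (toluene, 20–60 °C), in which the C2-symmetric pyrrolidine shields one diene face, should give the cycloadduct F8. Wittig methoxymethylenation as in step 2 gives the enol ether F9, and the acid work-up releases the auxiliary and comes back to the route at 6.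

Step 11. What may go wrong: incomplete acylation of the hindered C9 hydroxyl and Z to E isomerisation to tiglate on long heating. The fallback builds the angelate double bonds on the molecule. It sets out from 19: DCC/DMAP esterification with 2-[bis(2,2,2-trifluoroethoxy)phosphoryl]propanoic acid should give the bis-phosphonate F10, and Still–Gennari olefination (KHMDS, 18-crown-6, acetaldehyde, −78 °C) should form both (Z)-2-methylbut-2-enoates and come back to the route at 22.

Further compounds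
F1 | step 13 | tert-butyldimethylsilyl ether of 18 at O9 (3,9-bis-silyl ether diethyl acetal) | CCOC(OCC)[C@H](O[Si](C)(C)C(C)(C)C)[C@H]1CC[C@@H](O[Si](C)(C)C(C)(C)C)[C@H](C)[C@@]1(C)CC=C(C)C
F2 | step 13 | (2R)-2-(tert-butyldimethylsilyloxy)-2-[(1S,2R,3R,4R)-4-(tert-butyldimethylsilyloxy)-2,3-dimethyl-2-(3-methylbut-2-en-1-yl)cyclohexyl]acetaldehyde | O=C[C@H](O[Si](C)(C)C(C)(C)C)[C@H]1CC[C@@H](O[Si](C)(C)C(C)(C)C)[C@H](C)[C@@]1(C)CC=C(C)C
F3 | step 13 | 3α,9β-bis(tert-butyldimethylsilyloxy)-10βH-eremophil-11-en-8α-ol | C=C(C)[C@H]1C[C@@]2(C)[C@H](CC[C@@H](O[Si](C)(C)C(C)(C)C)[C@@H]2C)[C@@H](O[Si](C)(C)C(C)(C)C)[C@@H]1O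
F4 | step 13 | 3α,9β-bis(tert-butyldimethylsilyloxy)-10βH-eremophil-11-en-8-one | C=C(C)[C@H]1C[C@@]2(C)[C@H](CC[C@@H](O[Si](C)(C)C(C)(C)C)[C@@H]2C)[C@@H](O[Si](C)(C)C(C)(C)C)C1=O
F5 | step 13 | 3α,9β-dihydroxy-10βH-eremophil-11-en-8-one | C=C(C)[C@H]1C[C@@]2(C)[C@H](CC[C@@H](O)[C@@H]2C)[C@@H](O)C1=O
F6 | step 1 | (E)-4-[(2S,5S)-2,5-diphenylpyrrolidin-1-yl]but-3-en-2-one | CC(=O)/C=C/N1[C@H](c2ccccc2)CC[C@H]1c1ccccc1
F7 | step 1 | (2S,5S)-1-[(E)-3-(tert-butyldimethylsilyloxy)buta-1,3-dien-1-yl]-2,5-diphenylpyrrolidine | C=C(O[Si](C)(C)C(C)(C)C)/C=C/N1[C@H](c2ccccc2)CC[C@H]1c1ccccc1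
F8 | step 1 | analogue of 3 with (2S,5S)-2,5-diphenylpyrrolidin-1-yl in place of dimethylamino | O=C[C@]1(C)[C@@H](C)CC(O[Si](C)(C)C(C)(C)C)=C[C@@H]1N2[C@H](c3ccccc3)CC[C@H]2c2ccccc2
F9 | step 1 | analogue of 5 with (2S,5S)-2,5-diphenylpyrrolidin-1-yl in place of dimethylamino | COC=C[C@]1(C)[C@@H](C)CC(O[Si](C)(C)C(C)(C)C)=C[C@@H]1N2[C@H](c3ccccc3)CC[C@H]2c2ccccc2
F10 | step 11 | 3,9-bis{2-[bis(2,2,2-trifluoroethoxy)phosphoryl]propanoate} of 19 (phosphonate α-carbons unassigned) | CCOC(OCC)[C@H](OC(=O)C(C)P(=O)(OCC(F)(F)F)OCC(F)(F)F)[C@H]1CC[C@@H](OC(=O)C(C)P(=O)(OCC(F)(F)F)OCC(F)(F)F)[C@H](C)[C@@]1(C)CC=C(C)C
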